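## Retrosynthetic overview

- Numbering is that of eremophilane: ring A = C1–C5 and C10, ring B = C5–C10, C14 = methyl on C5, C15 = methyl on C4; β is the face of C14.
- Ring B carries the cis oxygens on C8/C9 and, across the ring from the C8–C9 bond, the fusion bond C5–C10. With a C6=C7 alkene this is a Diels–Alder retron: target 34 ⇒ cycloadduct 22 ⇒ triene 21, made of a 1-silyloxy diene (C5=C6–C7=C8), a (Z)-alkenylboronate (C9=C10, boron = latent O9) and the tether C4–C3–C2–C1, which becomes ring A.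
- A temporary thiolane joins C14 and C15 (thiocarbonyl ylide cycloaddition in, Raney nickel out). It fixes the cis C4/C5 methyl pair and the diene face. C2 travels as a TIPS-protected carbinol from (S)-epichlorohydrin.
- After the cycloaddition: C9–B → C9–OH; hydroboration of C6=C7 anti to O8 and Zweifel olefination give the 7β-isopropenyl group; then senecioate, acetate and the C2 ketone.
- Ring order: thiolane (temporary) → rings A and B together in step 15 → thiolane opened in step 18.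

Key step: step 15

Remark: the target is read as (4S,5R,7R,8R,9S,10S): 4β-Me, 5β-Me, 10β-H (cis-decalin), 7β-isopropenyl, 8α-OAc, 9α-O-senecioyl.

Remark: in step 8 the ylide is assumed to add to the Cα-Re face of the N-enoyl (2R)-bornane-10,2-sultam, the usual sense for uncatalysed additions to this auxiliary; if the sense proves opposite, the antipodal sultam is used in steps 5–9.

## Route

Step 1
Reactants: 1 (S)-epichlorohydrin
Product: 2 (S)-1-chloropent-4-en-2-ol
Conditions: CH2=CHMgBr, CuI (10 mol%), THF, −40 → −20 °C; aq NH4Cl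
Reagents that add atoms: vinylmagnesium bromide, C=C[Mg]Br
Why: Copper-catalysed Grignard opening of the epoxide (SN2 at the unsubstituted carbon) leaves the C–O stereocentre, the future C2, untouched.

Step 2
Reactants: 2 (S)-1-chloropent-4-en-2-ol
Product: 4 (S)-hept-1-en-6-yn-4-ol, via (S)-2-allyloxirane 3 (not isolated)
Conditions: lithium acetylide–ethylenediamine complex (2.5 equiv), DMSO, 0 °C → rt; H2O
Reagents that add atoms: lithium acetylide ethylenediamine complex, [Li]C#C.NCCN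
Why: The acetylide first closes the chlorohydrin to the epoxide (intramolecular Williamson etherification) and then opens it at the terminal carbon (SN2 epoxide opening), again without touching the carbinol centre.

Step 3
Reactants: 4 (S)-hept-1-en-6-yn-4-ol
Product: 5 (S)-4-(triisopropylsilyloxy)hept-1-en-6-yne
Conditions: TIPSOTf, 2,6-lutidine, CH2Cl2, 0 °C
Reagents that add atoms: triisopropylsilyl triflate, CC(C)[Si](C(C)C)(C(C)C)OS(=O)(=O)C(F)(F)F
Why: Silylation of the secondary alcohol (silyl ether protection) installs a bulky group that lasts to step 23 and sits equatorially in the later cycloaddition.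

Step 4
Reactants: 5 (S)-4-(triisopropylsilyloxy)hept-1-en-6-yne
Product: 7 (R)-3-(triisopropylsilyloxy)hex-5-ynal, via secondary ozonide 6 (not isolated)
Conditions: O3, CH2Cl2, −78 °C (stopped at first excess of ozone); PPh3, −78 °C → rt
Reagents that add atoms: ozone, [O-][O+]=O
Why: Ozonolysis with reductive work-up cleaves the terminal alkene far faster than the terminal alkyne and gives the β-silyloxy aldehyde.

Step 5
Reactants: 8 (1S)-(−)-2,10-camphorsultam
Product: 9 N-(bromoacetyl)-(2R)-bornane-10,2-sultam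
Conditions: NaH, THF, 0 °C; BrCH2COBr, 0 °C → rt
Reagents that add atoms: bromoacetyl bromide, BrCC(Br)=O
Why: N-Acylation of the sodium salt of the sultam by the acid bromide (nucleophilic acyl substitution) gives the imide.

Step 6
Reactants: 9 N-(bromoacetyl)-(2R)-bornane-10,2-sultam
Product: 10 N-[(diethoxyphosphoryl)acetyl]-(2R)-bornane-10,2-sultam
Conditions: P(OEt)3 (neat), 120 °C
Reagents that add atoms: triethyl phosphite, CCOP(OCC)OCC
Why: Michaelis–Arbuzov reaction of the primary α-bromo imide gives the phosphonate.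

Step 7
Reactants: 7 (R)-3-(triisopropylsilyloxy)hex-5-ynal; 10 N-[(diethoxyphosphoryl)acetyl]-(2R)-bornane-10,2-sultam
Product: 11 N-[(2E,5S)-5-(triisopropylsilyloxy)oct-2-en-7-ynoyl]-(2R)-bornane-10,2-sultam
Conditions: LiCl, i-Pr2NEt, MeCN, rt
Reagents that add atoms: none
Why: Horner–Wadsworth–Emmons olefination under mild LiCl/amine conditions gives the (E)-enoyl sultam and avoids β-elimination of the silyloxy group.

Step 8
Reactants: 11 N-[(2E,5S)-5-(triisopropylsilyloxy)oct-2-en-7-ynoyl]-(2R)-bornane-10,2-sultam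
Product: 12 N-{[(3R,4S)-4-[(2S)-2-(triisopropylsilyloxy)pent-4-yn-1-yl]thiolan-3-yl]carbonyl}-(2R)-bornane-10,2-sultam
Conditions: ClCH2SCH2SiMe3, CsF, MeCN, rt
Reagents that add atoms: chloromethyl trimethylsilylmethyl sulfide, C[Si](C)(C)CSCCl
Why: 1,3-Dipolar cycloaddition of the fluoride-generated thiocarbonyl ylide to the (E)-alkene is suprafacial (trans-3,4-thiolane) and the sultam should direct it to the Cα-Re face, which sets C4 as (S) while C5 is only a placeholder.

Step 9
Reactants: 12 thiolane acyl sultam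
Product: 13 [(3R,4S)-4-[(2S)-2-(triisopropylsilyloxy)pent-4-yn-1-yl]thiolan-3-yl]methanol
Conditions: LiBH4, THF, H2O (1 equiv), 0 °C → rt
Reagents that add atoms: none
Why: Reductive cleavage of the N-acyl sultam with LiBH4 gives the primary alcohol and returns the auxiliary.

Step 10
Reactants: 13 thiolane alkynol
Product: 16 [(3R,4S)-4-[(2S)-5-(4,4,5,5-tetramethyl-1,3,2-dioxaborolan-2-yl)-2-(triisopropylsilyloxy)pent-4-yn-1-yl]thiolan-3-yl]methanol, via dilithio alkoxide acetylide 14 (not isolated), via lithium alkynyl(isopropoxy)borate 15 (not isolated)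
Conditions: n-BuLi (2.2 equiv), THF, −78 °C; i-PrOBpin, −78 → −20 °C; HCl in Et2O, −78 °C
Reagents that add atoms: 2-isopropoxy-4,4,5,5-tetramethyl-1,3,2-dioxaborolane, CC(C)OB1OC(C)(C)C(C)(C)O1
Why: Borylation of the lithium acetylide with the isopropoxy borate followed by anhydrous acid is the standard preparation of alkynyl pinacol boronates, with the alkoxide as a spectator.

Step 11
Reactants: 16 alkynyl boronate
Product: 18 [(3R,4S)-4-[(2R,4Z)-5-(4,4,5,5-tetramethyl-1,3,2-dioxaborolan-2-yl)-2-(triisopropylsilyloxy)pent-4-en-1-yl]thiolan-3-yl]methanol, via borylalkenyl zirconocene 17 (not isolated)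
Conditions: Cp2Zr(H)Cl (2.3 equiv), THF, rt; H2O
Reagents that add atoms: none
Why: Hydrozirconation of the alkynylboronate is a syn addition that puts zirconium on the boron-bearing carbon, and protonolysis of the C–Zr bond with retention gives the (Z)-alkenylboronate.

Step 12
Reactants: 18 (Z)-alkenylboronate alcohol
Product: 19 (3R,4S)-4-[(2R,4Z)-5-(4,4,5,5-tetramethyl-1,3,2-dioxaborolan-2-yl)-2-(triisopropylsilyloxy)pent-4-en-1-yl]thiolane-3-carbaldehyde
Conditions: DMP, NaHCO3, CH2Cl2, 0 °C → rt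
Reagents that add atoms: none
Why: Dess–Martin oxidation of the primary alcohol is mild enough for the thioether and the alkenylboronate, and the α-centre (C5) made labile here is erased in step 14 anyway.

Step 13
Reactants: 19 thiolane aldehyde
Product: 20 (2E)-3-[(3S,4S)-4-[(2R,4Z)-5-(4,4,5,5-tetramethyl-1,3,2-dioxaborolan-2-yl)-2-(triisopropylsilyloxy)pent-4-en-1-yl]thiolan-3-yl]prop-2-enal
Conditions: Ph3P=CHCHO, toluene, 80 °C
Reagents that add atoms: (triphenylphosphoranylidene)acetaldehyde, O=CC=P(c1ccccc1)(c1ccccc1)c1ccccc1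
Why: Wittig olefination with the stabilised formyl ylide gives the (E)-enal.

Step 14
Reactants: 20 enal
Product: 21 (3S,4Z)-4-[(2E)-3-(tert-butyldimethylsilyloxy)prop-2-en-1-ylidene]-3-[(2R,4Z)-5-(4,4,5,5-tetramethyl-1,3,2-dioxaborolan-2-yl)-2-(triisopropylsilyloxy)pent-4-en-1-yl]thiolane
Conditions: TBSOTf, Et3N, CH2Cl2, −78 → 0 °C
Reagents that add atoms: tert-butyldimethylsilyl triflate, CC(C)(C)[Si](C)(C)OS(=O)(=O)C(F)(F)F
Why: Soft enolisation (O-silylation, then γ-deprotonation) of the s-trans enal should give the (1E)-silyl dienol ether with the unsubstituted ring CH2 (C14) cis to C7 as the less hindered exocyclic geometry, and wrong geometric isomers can be hydrolysed back to 20.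

Step 15
Reactants: 21 silyl dienol ether / (Z)-alkenylboronate triene
Product: 22 8α-(tert-butyldimethylsilyloxy)-9α-(pinacolatoboryl)-2α-(triisopropylsilyloxy)-14,15-epithio-10βH-eremophil-6-ene
Conditions: toluene (0.005 M, degassed), BHT (0.1 equiv), base-washed sealed vessel, 160 °C
Reagents that add atoms: none
Why: This is a thermal intramolecular Diels–Alder reaction (1,3,9-decatriene type), a concerted suprafacial [4+2] cycloaddition between the electron-rich 1-silyloxy diene C5=C6–C7=C8 and the boron-substituted (Z)-alkene C9=C10, whose polarisation (nucleophilic C5, C10 electrophilic β to boron) matches the regiochemistry imposed by the tether; the closest known reactions are thermal Diels–Alder additions of alkenylboronic esters to dienes and decatriene cyclisations. Ring B is closed by the cycloaddition itself and ring A as the six-membered ring defined by the four-atom tether C4–C3–C2–C1, in a chair-like transition state with the TIPS ether equatorial. C5 is controlled by C4: the tether hangs from one face of the thiolane, so the dienophile can reach only that face of the exocyclic diene, and the thiolane holds C15 syn to C14, which makes the arrangement leading to the cis C4/C5 methyl pair the built-in one. C10 and C9 follow from the (Z) dienophile geometry (C1 and boron cis), and C8 from the (E) enol ether, which places oxygen cis to the C5–C4 bond. The selectivity needed is the endo orientation of the tether (cis ring fusion): in that mode only H10 faces the inside CH2 (C14) of the diene, whereas the exo (trans-fused) mode pushes C1 against it, and a boron–diene secondary interaction adds to this. Because the boronate is only a weak dienophile, the [1,5]-hydrogen shift from C14 is the competing process to watch.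

Step 16
Reactants: 22 cycloadduct
Product: 23 8α-(tert-butyldimethylsilyloxy)-2α-(triisopropylsilyloxy)-14,15-epithio-10βH-eremophil-6-en-9α-ol
Conditions: H2O2 (30% aq), NaOH (3 M), THF, 0 °C
Reagents that add atoms: hydrogen peroxide, OO
Why: Oxidation of the secondary alkylboronate with basic peroxide (1,2-migration from boron to oxygen) proceeds with retention and gives the 9α-alcohol, while hydroperoxide anion is a poor oxidant for the thioether.

Step 17
Reactants: 23 homoallylic alcohol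
Product: 25 8α-(tert-butyldimethylsilyloxy)-7β-(pinacolatoboryl)-2α-(triisopropylsilyloxy)-14,15-epithio-10βH-eremophilan-9α-ol, via alkylborane 24 (not isolated)
Conditions: BH3·THF (3 equiv), THF, 0 °C → rt; pinacol, rt; H2O
Reagents that add atoms: borane–tetrahydrofuran complex, B.C1CCOC1; pinacol, CC(C)(O)C(C)(C)O
Why: Hydroboration is a syn addition that should place boron on C7 (adjacent to the allylic oxygen and away from quaternary C5) and on the β face, anti to the 8α-silyloxy group, which sets C7; pinacol then converts the borane into the boronic ester.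

Step 18
Reactants: 25 thiolane boronate
Product: 26 8α-(tert-butyldimethylsilyloxy)-7β-(pinacolatoboryl)-2α-(triisopropylsilyloxy)-10βH-eremophilan-9α-ol
Conditions: Raney nickel (Ni, W-2 grade, excess), EtOH, rt → 50 °C
Reagents that add atoms: none
Why: Raney nickel desulfurisation hydrogenolyses both C–S bonds of the thiolane, turning C14 and C15 into the cis-vicinal methyl groups without touching a stereocentre.

Step 19
Reactants: 26 secondary boronate
Product: 29 8α-(tert-butyldimethylsilyloxy)-2α-(triisopropylsilyloxy)-10βH-eremophil-11-en-9α-ol, via boronate ate complex 27 (not isolated), via β-iodoalkyl boronate 28 (not isolated)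
Conditions: isopropenyllithium (2.5 equiv), THF, −78 °C; I2, MeOH, −78 °C; NaOMe, MeOH, −78 °C → rt
Reagents that add atoms: isopropenyllithium, [Li]C(C)=C
Why: Zweifel olefination: iodine triggers 1,2-migration of C7 from boron to carbon with retention, and anti-elimination of boron and iodine by methoxide gives the isopropenyl group, β at C7.

Step 20
Reactants: 29 9α-alcohol
Product: 30 8α-(tert-butyldimethylsilyloxy)-2α-(triisopropylsilyloxy)-10βH-eremophil-11-en-9α-yl 3-methylbut-2-enoate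
Conditions: 3-methylbut-2-enoyl chloride, pyridine, DMAP (cat.), CH2Cl2, 0 °C → rt
Reagents that add atoms: 3-methylbut-2-enoyl chloride, CC(C)=CC(Cl)=O
Why: DMAP-catalysed acylation of the hindered axial alcohol (nucleophilic acyl substitution) with pyridine as the only base limits deconjugation of the senecioyl unit.

Step 21
Reactants: 30 senecioate
Product: 31 8α-hydroxy-2α-(triisopropylsilyloxy)-10βH-eremophil-11-en-9α-yl 3-methylbut-2-enoate
Conditions: HF·pyridine, pyridine, THF, 0 °C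
Reagents that add atoms: none
Why: Fluoride-mediated desilylation removes the secondary TBS ether well before the bulkier TIPS ether, and the acidic medium does not promote acyl migration.

Step 22
Reactants: 31 8α-alcohol
Product: 32 8α-acetoxy-2α-(triisopropylsilyloxy)-10βH-eremophil-11-en-9α-yl 3-methylbut-2-enoate
Conditions: Ac2O, pyridine, DMAP (cat.), CH2Cl2, rt
Reagents that add atoms: acetic anhydride, CC(=O)OC(C)=O
Why: Acetylation of the free equatorial C8 alcohol (nucleophilic acyl substitution).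

Step 23
Reactants: 32 diester TIPS ether
Product: 33 8α-acetoxy-2α-hydroxy-10βH-eremophil-11-en-9α-yl 3-methylbut-2-enoate
Conditions: TBAF, AcOH (1:1), THF, rt → 40 °C
Reagents that add atoms: none
Why: Buffered fluoride desilylation removes the TIPS ether without ester cleavage or acyl migration.

Step 24
Reactants: 33 2α-alcohol
Product: 34 (4S,5R,7R,8R,9S,10S)-8-acetoxy-2-oxoeremophil-11-en-9-yl 3-methylbut-2-enoate (CNP0150397.1)
Conditions: DMP, NaHCO3, CH2Cl2, 0 °C → rt
Reagents that add atoms: none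
Why: Dess–Martin oxidation of the secondary alcohol gives the C2 ketone under buffered, non-epimerising conditions.

## Compound list

1 | (S)-epichlorohydrin | ClC[C@@H]1CO1 | starting material
2 | (S)-1-chloropent-4-en-2-ol | ClC[C@@H](O)CC=C | intermediate
3 | (S)-2-allyloxirane (not isolated) | C=CC[C@H]1CO1 | intermediate
4 | (S)-hept-1-en-6-yn-4-ol | C#CC[C@@H](O)CC=C | intermediate
5 | (S)-4-(triisopropylsilyloxy)hept-1-en-6-yne | C#CC[C@@H](O[Si](C(C)C)(C(C)C)C(C)C)CC=C | intermediate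
6 | secondary ozonide of 5: 3-[(2R)-2-(triisopropylsilyloxy)pent-4-yn-1-yl]-1,2,4-trioxolane (not isolated) | C#CC[C@@H](O[Si](C(C)C)(C(C)C)C(C)C)CC1OCOO1 | intermediate
7 | (R)-3-(triisopropylsilyloxy)hex-5-ynal | C#CC[C@@H](O[Si](C(C)C)(C(C)C)C(C)C)CC=O | intermediate
8 | (1S)-(−)-2,10-camphorsultam [(2R)-bornane-10,2-sultam] | CC1(C)[C@@H]2CC[C@]13CS(=O)(=O)N[C@@H]3C2 | starting material
9 | N-(bromoacetyl)-(2R)-bornane-10,2-sultam | CC1(C)[C@@H]2CC[C@]13CS(=O)(=O)N(C(=O)CBr)[C@@H]3C2 | intermediate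
10 | N-[(diethoxyphosphoryl)acetyl]-(2R)-bornane-10,2-sultam | CC1(C)[C@@H]2CC[C@]13CS(=O)(=O)N(C(=O)CP(=O)(OCC)OCC)[C@@H]3C2 | intermediate
11 | N-[(2E,5S)-5-(triisopropylsilyloxy)oct-2-en-7-ynoyl]-(2R)-bornane-10,2-sultam | CC1(C)[C@@H]2CC[C@]13CS(=O)(=O)N(C(=O)/C=C/C[C@H](O[Si](C(C)C)(C(C)C)C(C)C)CC#C)[C@@H]3C2 | intermediate
12 | N-{[(3R,4S)-4-[(2S)-2-(triisopropylsilyloxy)pent-4-yn-1-yl]thiolan-3-yl]carbonyl}-(2R)-bornane-10,2-sultam | CC1(C)[C@@H]2CC[C@]13CS(=O)(=O)N(C(=O)[C@@H]4CSC[C@H]4C[C@H](O[Si](C(C)C)(C(C)C)C(C)C)CC#C)[C@@H]3C2 | intermediate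
13 | [(3R,4S)-4-[(2S)-2-(triisopropylsilyloxy)pent-4-yn-1-yl]thiolan-3-yl]methanol | C#CC[C@@H](O[Si](C(C)C)(C(C)C)C(C)C)C[C@@H]1CSC[C@H]1CO | intermediate
14 | dilithio alkoxide acetylide of 13 (not isolated) | [Li]C#CC[C@@H](O[Si](C(C)C)(C(C)C)C(C)C)C[C@@H]1CSC[C@H]1CO[Li] | intermediate
15 | lithium alkynyl(isopropoxy)(pinacolato)borate, lithium alkoxide (not isolated) | [Li+].[Li+].CC(C)O[B-]1(OC(C)(C)C(C)(C)O1)C#CC[C@@H](O[Si](C(C)C)(C(C)C)C(C)C)C[C@@H]2CSC[C@H]2C[O-] | intermediate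
16 | [(3R,4S)-4-[(2S)-5-(4,4,5,5-tetramethyl-1,3,2-dioxaborolan-2-yl)-2-(triisopropylsilyloxy)pent-4-yn-1-yl]thiolan-3-yl]methanol | CC1(C)OB(OC1(C)C)C#CC[C@@H](O[Si](C(C)C)(C(C)C)C(C)C)C[C@@H]1CSC[C@H]1CO | intermediate
17 | 1-boryl-1-(chlorozirconocenyl)alkene, zirconocene alkoxide (not isolated) | CC1(C)OB(OC1(C)C)/C(=C\C[C@@H](O[Si](C(C)C)(C(C)C)C(C)C)C[C@@H]1CSC[C@H]1CO[Zr](Cl)(C1C=CC=C1)C1C=CC=C1)[Zr](Cl)(C1C=CC=C1)C1C=CC=C1 | intermediate
18 | [(3R,4S)-4-[(2R,4Z)-5-(4,4,5,5-tetramethyl-1,3,2-dioxaborolan-2-yl)-2-(triisopropylsilyloxy)pent-4-en-1-yl]thiolan-3-yl]methanol | CC1(C)OB(OC1(C)C)/C=C\C[C@@H](O[Si](C(C)C)(C(C)C)C(C)C)C[C@@H]1CSC[C@H]1CO | intermediate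
19 | (3R,4S)-4-[(2R,4Z)-5-(4,4,5,5-tetramethyl-1,3,2-dioxaborolan-2-yl)-2-(triisopropylsilyloxy)pent-4-en-1-yl]thiolane-3-carbaldehyde | CC1(C)OB(OC1(C)C)/C=C\C[C@@H](O[Si](C(C)C)(C(C)C)C(C)C)C[C@@H]1CSC[C@H]1C=O | intermediate
20 | (2E)-3-[(3S,4S)-4-[(2R,4Z)-5-(4,4,5,5-tetramethyl-1,3,2-dioxaborolan-2-yl)-2-(triisopropylsilyloxy)pent-4-en-1-yl]thiolan-3-yl]prop-2-enal | CC1(C)OB(OC1(C)C)/C=C\C[C@@H](O[Si](C(C)C)(C(C)C)C(C)C)C[C@@H]1CSC[C@H]1/C=C/C=O | intermediate
21 | (3S,4Z)-4-[(2E)-3-(tert-butyldimethylsilyloxy)prop-2-en-1-ylidene]-3-[(2R,4Z)-5-(4,4,5,5-tetramethyl-1,3,2-dioxaborolan-2-yl)-2-(triisopropylsilyloxy)pent-4-en-1-yl]thiolane | CC1(C)OB(OC1(C)C)/C=C\C[C@@H](O[Si](C(C)C)(C(C)C)C(C)C)C[C@@H]1CSC/C1=C\C=C\O[Si](C)(C)C(C)(C)C | intermediate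
22 | 8α-(tert-butyldimethylsilyloxy)-9α-(pinacolatoboryl)-2α-(triisopropylsilyloxy)-14,15-epithio-10βH-eremophil-6-ene | C1=C[C@@]2(CS3)[C@H](C[C@@H](O[Si](C(C)C)(C(C)C)C(C)C)C[C@@H]2C3)[C@H](B4OC(C)(C)C(C)(C)O4)[C@@H]1O[Si](C)(C)C(C)(C)C | intermediate
23 | 8α-(tert-butyldimethylsilyloxy)-2α-(triisopropylsilyloxy)-14,15-epithio-10βH-eremophil-6-en-9α-ol | C1=C[C@@]2(CS3)[C@H](C[C@@H](O[Si](C(C)C)(C(C)C)C(C)C)C[C@@H]2C3)[C@H](O)[C@@H]1O[Si](C)(C)C(C)(C)C | intermediate
24 | 7β-boranyl 9-O-boranyl derivative of 23 (not isolated) | [BH2][C@H]1C[C@@]2(CS3)[C@H](C[C@@H](O[Si](C(C)C)(C(C)C)C(C)C)C[C@@H]2C3)[C@H](O[BH2])[C@@H]1O[Si](C)(C)C(C)(C)C | intermediate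
25 | 8α-(tert-butyldimethylsilyloxy)-7β-(pinacolatoboryl)-2α-(triisopropylsilyloxy)-14,15-epithio-10βH-eremophilan-9α-ol | CC1(C)OB(OC1(C)C)[C@H]2C[C@@]3(CS4)[C@H](C[C@@H](O[Si](C(C)C)(C(C)C)C(C)C)C[C@@H]3C4)[C@H](O)[C@@H]2O[Si](C)(C)C(C)(C)C | intermediate
26 | 8α-(tert-butyldimethylsilyloxy)-7β-(pinacolatoboryl)-2α-(triisopropylsilyloxy)-10βH-eremophilan-9α-ol | CC1(C)OB(OC1(C)C)[C@H]2C[C@@]3(C)[C@H](C[C@@H](O[Si](C(C)C)(C(C)C)C(C)C)C[C@@H]3C)[C@H](O)[C@@H]2O[Si](C)(C)C(C)(C)C | intermediate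
27 | lithium isopropenyl boronate ate complex of 26, lithium alkoxide (not isolated) | [Li+].[Li+].C=C(C)[B-]1(OC(C)(C)C(C)(C)O1)[C@H]2C[C@@]3(C)[C@H](C[C@@H](O[Si](C(C)C)(C(C)C)C(C)C)C[C@@H]3C)[C@H]([O-])[C@@H]2O[Si](C)(C)C(C)(C)C | intermediate
28 | β-iodoalkyl boronic ester after 1,2-migration, lithium alkoxide (not isolated) | [Li+].ICC(C)(B1OC(C)(C)C(C)(C)O1)[C@H]2C[C@@]3(C)[C@H](C[C@@H](O[Si](C(C)C)(C(C)C)C(C)C)C[C@@H]3C)[C@H]([O-])[C@@H]2O[Si](C)(C)C(C)(C)C | intermediate
29 | 8α-(tert-butyldimethylsilyloxy)-2α-(triisopropylsilyloxy)-10βH-eremophil-11-en-9α-ol | C=C(C)[C@H]1C[C@@]2(C)[C@H](C[C@@H](O[Si](C(C)C)(C(C)C)C(C)C)C[C@@H]2C)[C@H](O)[C@@H]1O[Si](C)(C)C(C)(C)C | intermediate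
30 | 8α-(tert-butyldimethylsilyloxy)-2α-(triisopropylsilyloxy)-10βH-eremophil-11-en-9α-yl 3-methylbut-2-enoate | C=C(C)[C@H]1C[C@@]2(C)[C@H](C[C@@H](O[Si](C(C)C)(C(C)C)C(C)C)C[C@@H]2C)[C@H](OC(=O)C=C(C)C)[C@@H]1O[Si](C)(C)C(C)(C)C | intermediate
31 | 8α-hydroxy-2α-(triisopropylsilyloxy)-10βH-eremophil-11-en-9α-yl 3-methylbut-2-enoate | C=C(C)[C@H]1C[C@@]2(C)[C@H](C[C@@H](O[Si](C(C)C)(C(C)C)C(C)C)C[C@@H]2C)[C@H](OC(=O)C=C(C)C)[C@@H]1O | intermediate
32 | 8α-acetoxy-2α-(triisopropylsilyloxy)-10βH-eremophil-11-en-9α-yl 3-methylbut-2-enoate | C=C(C)[C@H]1C[C@@]2(C)[C@H](C[C@@H](O[Si](C(C)C)(C(C)C)C(C)C)C[C@@H]2C)[C@H](OC(=O)C=C(C)C)[C@@H]1OC(C)=O | intermediate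
33 | 8α-acetoxy-2α-hydroxy-10βH-eremophil-11-en-9α-yl 3-methylbut-2-enoate | C=C(C)[C@H]1C[C@@]2(C)[C@H](C[C@@H](O)C[C@@H]2C)[C@H](OC(=O)C=C(C)C)[C@@H]1OC(C)=O | intermediate
34 | (4S,5R,7R,8R,9S,10S)-8-acetoxy-2-oxoeremophil-11-en-9-yl 3-methylbut-2-enoate (CNP0150397.1) | C=C(C)[C@H]1C[C@@]2(C)[C@H](CC(=O)C[C@@H]2C)[C@H](OC(=O)C=C(C)C)[C@@H]1OC(C)=O | target

## Step count and risks

Total step count: 24. Longest linear sequence: 22 (steps 1–4 and 7–24); steps 5–6 prepare the olefination reagent 10.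

Steps most likely to fail:

1. **Step 15 (cycloaddition).** The weakly activated boronate may cyclise too slowly, so that the [1,5]-hydrogen shift from the inside CH2 or loss of the silyl dienol ether takes over, and the preference for the endo-tether (cis-fused) mode may be insufficient. The fallback sets out from 20 and comes back at 22. Enal 20 is converted with isopropenyl acetate and TsOH into the dienyl acetate F1, a diene that tolerates a boron halide. BCl3 at −78 °C exchanges pinacol for chloride to give the alkenyldichloroborane F2, a far stronger and endo-selective dienophile that should cyclise below 0 °C to the dichloroboryl cycloadduct F3. Pinacol and Et3N re-form the boronic ester as the acetoxy boronate F4. K2CO3 in MeOH removes the acetate to give the hydroxy boronate F5, and TBSOTf with 2,6-lutidine gives 22.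

2. **Step 17 (hydroboration).** Boron may be delivered to C6, or to the α face by the 9-O-boranyl group formed in the flask. The fallback sets out from 23 and comes back at 29. Alcohol 23 is silylated at O9 (TESOTf, 2,6-lutidine) to the bis-silyl ether F6, so that both α-oxygens are bulky ethers and no O–B–H unit can deliver hydride. Hydroboration and pinacol then give the boronate F7, Raney nickel gives the dimethyl boronate F8, and Zweifel olefination gives the isopropenyl TES ether F9. PPTS in MeOH removes only the TES group and returns 29.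

3. **Step 18 (desulfurisation).** The C7–B bond may be lost on the nickel surface (protodeboronation), or the second C–S bond may be cleaved incompletely. The fallback sets out from 23 and comes back at 26. The order is changed: 23 is desulfurised first with acetone-deactivated Raney nickel, which should spare the cis-disubstituted alkene, to give the dimethyl alkene F10. Hydroboration and pinacol as in step 17 then give 26.

Further compounds

F1 | step 15 | dienyl acetate, acetoxy analogue of 21 | CC1(C)OB(OC1(C)C)/C=C\C[C@@H](O[Si](C(C)C)(C(C)C)C(C)C)C[C@@H]1CSC/C1=C\C=C\OC(C)=O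
F2 | step 15 | (Z)-alkenyldichloroborane from F1 (not isolated) | ClB(Cl)/C=C\C[C@@H](O[Si](C(C)C)(C(C)C)C(C)C)C[C@@H]1CSC/C1=C\C=C\OC(C)=O
F3 | step 15 | 8α-acetoxy-9α-(dichloroboryl)-2α-(triisopropylsilyloxy)-14,15-epithio-10βH-eremophil-6-ene (not isolated) | C1=C[C@@]2(CS3)[C@H](C[C@@H](O[Si](C(C)C)(C(C)C)C(C)C)C[C@@H]2C3)[C@H](B(Cl)Cl)[C@@H]1OC(C)=O
F4 | step 15 | 8α-acetoxy-9α-(pinacolatoboryl)-2α-(triisopropylsilyloxy)-14,15-epithio-10βH-eremophil-6-ene | C1=C[C@@]2(CS3)[C@H](C[C@@H](O[Si](C(C)C)(C(C)C)C(C)C)C[C@@H]2C3)[C@H](B4OC(C)(C)C(C)(C)O4)[C@@H]1OC(C)=O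
F5 | step 15 | 9α-(pinacolatoboryl)-2α-(triisopropylsilyloxy)-14,15-epithio-10βH-eremophil-6-en-8α-ol | C1=C[C@@]2(CS3)[C@H](C[C@@H](O[Si](C(C)C)(C(C)C)C(C)C)C[C@@H]2C3)[C@H](B4OC(C)(C)C(C)(C)O4)[C@@H]1O
F6 | step 17 | 9-O-triethylsilyl ether of 23 | C1=C[C@@]2(CS3)[C@H](C[C@@H](O[Si](C(C)C)(C(C)C)C(C)C)C[C@@H]2C3)[C@H](O[Si](CC)(CC)CC)[C@@H]1O[Si](C)(C)C(C)(C)C
F7 | step 17 | 9-O-triethylsilyl ether of 25 | CC1(C)OB(OC1(C)C)[C@H]2C[C@@]3(CS4)[C@H](C[C@@H](O[Si](C(C)C)(C(C)C)C(C)C)C[C@@H]3C4)[C@H](O[Si](CC)(CC)CC)[C@@H]2O[Si](C)(C)C(C)(C)C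
F8 | step 17 | 9-O-triethylsilyl ether of 26 | CC1(C)OB(OC1(C)C)[C@H]2C[C@@]3(C)[C@H](C[C@@H](O[Si](C(C)C)(C(C)C)C(C)C)C[C@@H]3C)[C@H](O[Si](CC)(CC)CC)[C@@H]2O[Si](C)(C)C(C)(C)C
F9 | step 17 | 9-O-triethylsilyl ether of 29 | C=C(C)[C@H]1C[C@@]2(C)[C@H](C[C@@H](O[Si](C(C)C)(C(C)C)C(C)C)C[C@@H]2C)[C@H](O[Si](CC)(CC)CC)[C@@H]1O[Si](C)(C)C(C)(C)C
F10 | step 18 | 8α-(tert-butyldimethylsilyloxy)-2α-(triisopropylsilyloxy)-10βH-eremophil-6-en-9α-ol | C1=C[C@@]2(C)[C@H](C[C@@H](O[Si](C(C)C)(C(C)C)C(C)C)C[C@@H]2C)[C@H](O)[C@@H]1O[Si](C)(C)C(C)(C)C
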